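The data are calculated with constants of no real substance; the scatter is artificial.

Start with the easy step: the catalyst enters both steps towards product and comes out unchanged, so if each step runs in proportion to it, progress follows loading times time, which I call catalyst time. No earlier run changes the loading, so this is a guess.

| flask | substrate | coupling partner | catalyst | remark | time |
|---|---|---|---|---|---|
| east | 0.37 M | 0.57 equiv | 0.1 mol% | run made earlier |  |
| north | 0.37 M | 1.2 equiv | 0.1 mol% | run made earlier |  |
| spring | 0.37 M | 0.400 equiv | 0.1 mol% |  | 30 min |
| dusk | 0.37 M | 0.800 equiv | 0.03 mol% |  | 30 min |
| autumn | 0.37 M | 0.800 equiv | 0.3 mol% |  | 30 min |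
| summer | 0.37 M | 0.800 equiv | 0.05 mol% |  | 30 min |
| dawn | 0.37 M | 0.800 equiv | 0.1 mol% |  | 30 min |

- east (time / min: product / %): 1.50: 2; 3.00: 0; 6.00: 2; 12.0: 7; 20.0: 13
- north (time / min: product / %): 2.00: 0; 5.00: 1; 10.0: 7; 15.0: 12; 20.0: 21

(standard deviation of a reading: 2 percentage points)

* all flasks from highest to lowest amount of product, in percent of the substrate charged, at 30 min (spring / dusk / autumn / summer / dawn)
* the amount of product, in percent of the substrate charged of the flask you put first, at 30 min
* the amount of product, in percent of the substrate charged of the flask you put last, at 30 min

- percentages count the substrate that a species holds: one idle adduct counts as two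
- product is meant together with its idle adduct
- steps thought possible: substrate + catalyst -> catalyst + intermediate; coupling partner + catalyst + intermediate -> catalyst + product; substrate + product <-> idle adduct
- in an amount of product, one idle adduct counts as one product
- no earlier run changes the charge of catalyst; that part of a forecast is a guess

The rate of product starts near zero and then grows: north reads 1% after 5.00 min but 21% after 20.0 min. That is the pattern of a product made through an intermediate, so early on I take the rate as rising in step with catalyst time and the product as rising with its square.

A straight line between the last readings of east and north gives, at 0.800 equiv, 0.1 mol% and 20.0 min, the yardstick 15.9%, a reading with its scatter. The unslowed product is this yardstick times the square of the catalyst-time ratio to those settings. For dawn that gives 35.8%. Autumn's ratio of 4.50 gives 322%, which is impossible, so the slowing must be counted.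

Each product takes one coupling partner, the limiting reagent at 0.800 equiv, so autumn's ceiling is 80.0%. I let the unslowed product shrink by the factor 1 − product/ceiling and put the answer back in; the value that comes back unchanged is unslowed product / (1 + unslowed product/ceiling). Autumn comes to 64.1%, with a factor of 0.199, and dawn to 24.7%, with 0.691.

Read off the last readings of the two runs, with their scatter, the order in coupling partner is 0.644. Spring, with half of dawn's partner and a ceiling of 40.0%, then comes to 14.6%. Summer comes to 8.05% and dusk to 3.10%.

The forecast says autumn > dawn > spring > summer > dusk, with 50% for autumn and 3% for dusk, on the ground that “the effective time is catalyst × time”; its top lies lower than mine.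

The simulation gives autumn > dawn > spring > summer > dusk: autumn 53.6%, dawn 22.7%, spring 13.1%, summer 8.77%, dusk 3.75%.

    substrate + catalyst → catalyst + intermediate (k = 1.60 M⁻¹ s⁻¹)
    coupling partner + catalyst + intermediate → catalyst + product (k = 5.00 M⁻² s⁻¹)
    substrate + product ⇌ idle adduct, settled at all times (K = 29.0 M⁻¹)

My autumn stands 11 percentage points above the simulated value. Take a neighbour of autumn with 1.2 mol% of catalyst. Its catalyst-time ratio is 18.0, so the yardstick gives 5158% unslowed, and the same ceiling brings that down to 78.8%. The neighbour gives 76.9%, which is less than the ceiling. Of its coupling partner, 3.9% of the charge is left unbound.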